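I start with the easy step: I let Q take up L one to one and give J, which is how I read the quick early fall of Q and rise of J in both earlier runs.

all flasks: Q 0.057 M; Z 0.114 M

| flask | L | remark | time |
|---|---|---|---|
| birch | 0.079 M | run made earlier |  |
| ash | 0.14 M | run made earlier |  |
| teal | 0.0600 M |  | 25 min |
| blue | 0.120 M |  | 25 min |

| run | time / min | Q / % | X / % | J / % |
|---|---|---|---|---|
| birch | 1.33 | 53 | 3 | 50 |
| birch | 4.00 | 26 | 5 | 70 |
| birch | 8.00 | 18 | 13 | 68 |
| birch | 10.0 | 15 | 16 | 63 |
| birch | 15.0 | 15 | 27 | 57 |
| birch | 20.0 | 9 | 29 | 61 |
| birch | 25.0 | 13 | 34 | 53 |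
| ash | 2.00 | 19 | 2 | 79 |
| ash | 3.00 | 9 | 9 | 85 |
| ash | 5.00 | 6 | 14 | 80 |
| ash | 8.00 | 3 | 27 | 72 |
| ash | 10.0 | 0 | 37 | 63 |
| ash | 15.0 | 0 | 51 | 48 |
| ash | 25.0 | 1 | 68 | 32 |

(scatter of a reading: 2 percentage points)

- which of these there is most of at the end, counted by the Q in it, teal (X / J / Q)
- which of these there is most of at the end, counted by the Q in it, blue (X / J / Q)
- final amount of the leader among these, as a percentage of the Q charged, in teal
- final amount of the leader among these, as a percentage of the Q charged, in blue

- the numbers in the tables scatter with a standard deviation of 2 percentage points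
- a reading or a percentage of X counts all its forms, free or not

On that step by itself, the 1.05 equivalents of L in teal cover the Q. But birch, with 1.39 equivalents, stalls at about 13.0% of its Q. I take L as used up there, so of its 0.079 M, 0.0496 M went to Q and 0.0294 M elsewhere.

The second step I add is L with Z, the other reagent charged, which costs birch 25.8% of its Z. If Q and Z each take L at a rate proportional to their own concentration, ln(Q charged / Q left) over ln(Z charged / Z left) stays constant. I call this ratio the split, a selectivity factor, and birch reads 6.84.

The split tells what leaving a given Q costs in L. In teal, leaving 25.0% takes 0.0637 M and leaving 33.3% takes 0.0549 M. Teal holds 0.0600 M, less than the first and more than the second, so Q stops near 28.5%, with L the limiting reagent. Blue holds 0.120 M, more than the 0.112 M that leaving 1.00% takes, so there Q gives out first.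

Last comes X, which at 25 min stands higher in ash than in birch, 68% against 34%. I let J become X through what L and Z made, one for one, which caps X at 51.6% in birch and 33.8% in teal. Birch's climb toward its cap reads 0.0470 /min. So teal reaches X 23.3% and J 48.2%, and J leads. For blue I interpolate X between birch and ash by L, which gives X 56.9% and J 42.1%, and X leads.

The forecast, “leaving almost no spare L”, puts J first in teal at 61% (50% to 72%), more than my 48.2%, and X first in blue at 56% (48% to 64%).

The flasks give J at 50.0% in teal, with X 22.5% and Q 27.5%, and X at 60.0% in blue, with J 39.0%.

    Q + L → J (k = 9.03 /M/min)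
    L + Z → G (k = 1.24 /M/min)
    J + G → X (k = 1.73 /M/min)
    L + X ⇌ D, settled at all times (K = 43.0 /M)

The neighbouring flask is blue charged with 0.14 M of Q. With the same split, leaving 25.0% of that Q takes 0.126 M of L and leaving 33.3% takes 0.110 M. It holds 0.120 M of L, less than the first and more than the second, so by this reckoning Q should stop near 28.1%. In that neighbouring flask, J leads at 59.7%, X reaches 12.8%, L stands at 0.00704% of its charge, and Q ends at 27.5%.

All runs stem from a simulated flask for substances that don't exist.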